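What is left over in these vessels is part substrate, part dormant form.

the same everywhere: substrate 3.0 M

| flask | remark | time |
|---|---|---|
| autumn | a single well-mixed tank run continuously and read at steady state, 40.0 d in it on average |  |
| dawn | everything together in a closed stirred flask, run for 8.0 d | 8.0 d |
| dusk | a single well-mixed tank run continuously and read at steady state, 8.0 d in it on average |  |

    substrate ⇌ product + released group (K1 = 71.8 M, k1 = 0.0154 /h)
    substrate ⇌ dormant form (K2 = 0.587, k2 = 0.0393 /h)

- the stated concentrations are those of everything mixed, before any reaction; amounts are the same in each set-up
- run time (dawn): 8.0 d

* the set-up with the highest amount of product at the outlet or at the end, in percent of the substrate put in ("none" if the first two lie within 2 percentage points) (autumn / dawn / dusk / none)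
* amount of product at the outlet or at the end, in percent of the substrate put in, autumn
* amount of product at the outlet or at the end, in percent of the substrate put in, dawn
* amount of product at the outlet or at the end, in percent of the substrate put in, dusk

The hunch that the closed flask wins deserves a number, so solve both ends and join them. At the early end, substrate enters dormant form at 0.0393 /h and leaves by step 1 at 0.0154 /h. That exchange is faster, so a pre-equilibrium is a fair reading. The leftover pool then holds 63.0% as substrate, and it falls with the working constant, step 1's constant times that share, 0.00970 /h.

At the late end, the way back counts, with constant 2.14 × 10⁻⁴ /M/h on product times released group, which are equal here. The joined balance stops at 94.1% of the charge.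

In a tank, the joined rate equals product leaving per residence time. That gives 85.9% for autumn and 63.3% for dusk. In dawn, the closed flask closes on that stop with constant 0.0109 /h and reaches 82.0%. So this reckoning goes against the hunch: autumn stands higher than dawn by 3.9 percentage points.

The forecast names autumn, with 85.9% for autumn (84.5% to 87%), 81.5% for dawn (79% to 84%) and 63.9% for dusk (62% to 66%), where the tank “loses out to backmixing”. The dawn figure reckoned here is higher than the forecast's.

The flasks give autumn first, with 86.0% in autumn, 81.4% in dawn and 64.0% in dusk. The autumn outlet still carries 8.90% of the charge as substrate. Now strike out dormant form in dusk: the working constant 0.00970 /h returns to 0.0154 /h, which is larger, and the same tank balance gives 73.1%. The dusk run with that step struck out stands at 73.1%.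

Its constants were set for the occasion; what happens was integrated by code.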